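All runs are simulated on assumed constants, noise included.

Hour by hour the substrate in the dusk run falls by a roughly steady fraction, as read 0.314 /h between 1.50 h and 5.00 h and 0.384 /h between 5.00 h and 8.00 h, which looks like pseudo-first-order behaviour. We take 0.346 /h across the whole span.

| flask | substrate | reagent | free catalyst | second catalyst | remark | time |
|---|---|---|---|---|---|---|
| dusk | 10 mM | 1.3 equiv | 0.89 mol% | 15 mol% | run made earlier |  |
| winter | 10 mM | 1.3 equiv | 0.6 mol% | 15 mol% | run made earlier |  |
| noon | 10 mM | 1.3 equiv | 1.3 mol% | 15 mol% | run made earlier |  |
| midnight | 10 mM | 1.3 equiv | 0.89 mol% | 7.5 mol% | run made earlier |  |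
| alder | 10 mM | 1.30 equiv (fed, over 25 h) | 0.89 mol% | 15 mol% | all else is in the flask from the start; the feed brings no volume worth counting | 40 h |
| ash | 10 mM (fed, over 25 h) | 1.30 equiv | 0.89 mol% | 15 mol% | all else is in the flask from the start; the feed brings no volume worth counting | 40 h |
| larch | 10 mM | 1.30 equiv | 0.89 mol% | 15 mol% | everything together at the start | 40 h |

| run | time / h | target / % | substrate / % |
|---|---|---|---|
| dusk | 1.50 | 17 | 57 |
| dusk | 5.00 | 53 | 19 |
| dusk | 8.00 | 66 | 6 |
| dusk | 12.0 | 70 | 4 |
| dusk | 20.0 | 72 | 0 |
| dusk | 25.0 | 72 | 0 |
| winter | 3.00 | 27 | 46 |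
| winter | 5.00 | 40 | 25 |
| winter | 8.00 | 53 | 13 |
| winter | 15.0 | 63 | 3 |
| winter | 25.0 | 63 | 2 |
| winter | 40.0 | 68 | 0 |
| noon | 3.00 | 50 | 23 |
| noon | 5.00 | 67 | 12 |
| noon | 8.00 | 74 | 5 |
| noon | 15.0 | 79 | 1 |
| noon | 25.0 | 79 | 1 |
| noon | 40.0 | 77 | 1 |
| midnight | 8.00 | 63 | 7 |
| midnight | 15.0 | 69 | 3 |
| midnight | 25.0 | 73 | 0 |
| midnight | 30.0 | 73 | 3 |
| midnight | 40.0 | 72 | 0 |

(readings scatter by 1.5 percentage points)

- the numbers in the tables scatter with a standard deviation of 1.5 percentage points

- the flask with the highest amount of target, in percent of the substrate charged ("all alike" if they lie within 1.5 percentage points) (alder / ash / larch / all alike)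
- final target, as a percentage of the substrate charged, in alder
- final target, as a percentage of the substrate charged, in ash
- final target, as a percentage of the substrate charged, in larch

Follow one substrate molecule: it takes either the catalysed road to target or a loss road. We call the rate of the first over the rate of the second the fork odds ω, a selectivity factor, read at the end of a run as target over the part that is not target: 2.57 for dusk. Noon differs from dusk in free catalyst, and its 79% at 15.0 h gives ω = 3.76. So, as read, ω rose by a factor 1.46 for a factor 1.46 in catalyst, and noon ends higher than dusk. Midnight, with second catalyst halved, ends at 72%, close to dusk. A roughly steady fraction suggests that substrate cancels from ω, and we assume the loss to be substrate meeting reagent, with ω proportional to free catalyst over reagent; the earlier runs hold reagent at 1.3 equiv, so this is an assumption and not a reading.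

Our reckoning follows. Larch repeats the recipe of dusk, so we put it near 72%, and since substrate cancels from ω in our reading, we put ash near the same value. In alder, suppose the catalysed road takes substrate without waiting for reagent, at 0.249 /h, a lifetime τ of 4.01 h, shorter than the feed of 25 h. Over one τ the feed delivers 16.0% of the reagent charge, while dusk starts with the whole of it, so we take the reagent that a substrate molecule meets in alder as 6.23 times lower than in dusk. This estimate makes ω about 16.0 and target in alder about 94.1%, above our figure for ash and larch.

The forecast differs: ash highest, with 72% in alder, 88% in ash and 72% in larch, on the ground that “Feeding substrate holds it near 14% of charge, so selectivity is about 0.89, giving roughly 88%.”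

The flasks give 99.6% in alder, 74.6% in ash and 73.7% in larch.

    substrate + free catalyst → free catalyst + open intermediate (k = 2750 /M/h)
    second catalyst + open intermediate ⇌ catalyst intermediate (K = 92.7 /M, k = 989 /M/h)
    reagent + catalyst intermediate → second catalyst + target (k = 25300 /M/h)
    substrate + reagent → uncatalysed product (k = 10.4 /M/h)

In larch at 2.19 h, the free-catalyst step uses substrate 2.8 times as fast as the step with reagent, and the end ratio of target to uncatalysed product, our ω, is 2.81. In alder that ratio is 223, above our 16.0, with reagent at 20.0 h at 5.27% of its charge against 23.3% in larch. A neighbour of larch at 2.5 mM substrate, equivalents and loadings held, stands at 40.0 h with 4.44% substrate left, 25.9% uncatalysed product and 68.2% target, a ratio of target to uncatalysed product of 2.63.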